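**Retrosynthetic overview**
1. The butenolide ring O–C16(=O)–C13=C14–C15 is made last. Its ring oxygen is a carboxylate oxygen of C16, C13 is α to C16 and can carry a phosphonate, and C14 (sp2 CH) and C15 (OCH2) are a vicinal aldehyde/alkyl-halide pair. C15–O (carboxylate SN2) and C13=C14 (intramolecular Horner–Wadsworth–Emmons) are therefore formed in one flask from a C13-phosphono C16-acid and BrCH2CHO; the ring has no stereocentre, so both C13 epimers of the precursor converge.
2. C12–C13: C-alkylation of the diethylphosphonoacetic acid dianion by the C12 iodide.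
3. Decalin: rings A, then B, are closed in one Mn(III)/Cu(II) oxidative radical cascade of an acyclic 2-methyl-3-oxo ester carrying an 8-phenylmenthyl auxiliary. This sets C4, C5, C9 and C10 and leaves C3=O, the C19 ester and the C8=C17 alkene.
4. C3–OH by axial hydride delivery, C17–OH by hydroboration, C8 by a thermodynamic funnel (aldehyde epimerisation to the equatorial isomer), C19–OH by LiAlH4 with release of the auxiliary.
5. Polyene from geranyl chloride: one-carbon homologation (C12), allylic oxidation of the E-methyl group (C1), bromide, dianion alkylation.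

Key step: step 16

Remark on descriptors: labdane numbering is used; α/β give the actual faces in the target series, in which C-20 (10-CH3), C-19, 3-OH and the C-9 side chain are α, H-5 and H-9 are β, and C-17 is β (equatorial).
Assumption: under non-chelating Mn(OAc)3/Cu(OAc)2/AcOH conditions the (1S,2R,5S)-8-phenylmenthyl ester is taken to direct the cyclisation to the 10α-methyl series (mirror image of the sense known for the (1R,2S,5R) auxiliary in the podocarpate series); if the sense is the reverse, the antipodal auxiliary is used and nothing else changes.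

**Route**

Step 1
Reactants: 1 geranyl chloride
Product: 3 homogeraniol, via homogeranyl(isopropoxy)dimethylsilane 2 (not isolated)
Conditions: ClMgCH2SiMe2(Oi-Pr) (from ClCH2SiMe2(Oi-Pr) and Mg, THF), Li2CuCl4 (cat.), THF, 0 °C to rt; then KF, KHCO3, 30% H2O2, MeOH/THF, rt
Reagents that add atoms: (isopropoxydimethylsilyl)methylmagnesium chloride CC(C)O[Si](C)(C)C[Mg]Cl; hydrogen peroxide OO
Why: Copper-catalysed α-selective (SN2) coupling of the allylic chloride with Tamao's hydroxymethyl-anion Grignard reagent, followed by Tamao oxidation of the C–Si bond, adds the C12 carbinol carbon without touching the E-trisubstituted alkene.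

Step 2
Reactants: 3 homogeraniol
Product: 4 homogeranyl benzyl ether
Conditions: NaH, BnBr, Bu4NI (cat.), THF, 0 °C to rt
Reagents that add atoms: benzyl bromide BrCc1ccccc1
Why: Williamson etherification gives a C12–O protecting group that should survive oxidative radical, hydride, borane and base conditions.

Step 3
Reactants: 4 homogeranyl benzyl ether
Product: 5 (2E,6E)-9-(benzyloxy)-2,6-dimethylnona-2,6-dien-1-ol
Conditions: SeO2 (cat.), t-BuOOH, salicylic acid (cat.), CH2Cl2, rt
Reagents that add atoms: tert-butyl hydroperoxide CC(C)(C)OO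
Why: Sharpless SeO2/t-BuOOH allylic oxidation (ene reaction, then [2,3] shift) should select the E-methyl group of the terminal, most electron-rich trisubstituted alkene and give the E-allylic alcohol that becomes C1.

Step 4
Reactants: 5 (2E,6E)-9-(benzyloxy)-2,6-dimethylnona-2,6-dien-1-ol
Product: 6 (2E,6E)-9-(benzyloxy)-1-bromo-2,6-dimethylnona-2,6-diene
Conditions: CBr4, PPh3, CH2Cl2, 0 °C
Reagents that add atoms: carbon tetrabromide BrC(Br)(Br)Br
Why: Appel bromination of a primary allylic alcohol should proceed without allylic transposition or loss of E geometry.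

Step 5
Reactants: 7 ethyl 2-methylacetoacetate; 8 (+)-8-phenylmenthol, (1S,2R,5S)
Product: 9 (1S,2R,5S)-8-phenylmenthyl 2-methyl-3-oxobutanoate
Conditions: DMAP (cat.), toluene, reflux, removal of EtOH (4 Å sieves)
Reagents that add atoms: none
Why: DMAP-catalysed transesterification of a β-keto ester (through the acylketene) loads the chiral auxiliary on the future C19 carboxyl.

Step 6
Reactants: 9 (1S,2R,5S)-8-phenylmenthyl 2-methyl-3-oxobutanoate; 6 (2E,6E)-9-(benzyloxy)-1-bromo-2,6-dimethylnona-2,6-diene
Product: 10 (1S,2R,5S)-8-phenylmenthyl (6E,10E)-13-(benzyloxy)-2,6,10-trimethyl-3-oxotrideca-6,10-dienoate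
Conditions: LDA (2.1 equiv), THF, −78 to 0 °C; then 6, 0 °C to rt; dilute HCl quench
Reagents that add atoms: none
Why: Huckin–Weiler dianion alkylation: the more basic γ-carbanion of the β-keto ester dianion is alkylated (SN2) by the allylic bromide, forming C1–C2; the C4 epimers are inconsequential because C4 becomes a radical.

Step 7
Reactants: 10 (1S,2R,5S)-8-phenylmenthyl (6E,10E)-13-(benzyloxy)-2,6,10-trimethyl-3-oxotrideca-6,10-dienoate
Product: 11 (1S,2R,5S)-8-phenylmenthyl 12-(benzyloxy)-3-oxo-13,14,15,16-tetranorlabd-8(17)-en-19-oate (10α-CH3, 5β-H, 9β-H, 4α-CO2R axial, 4β-CH3)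
Conditions: Mn(OAc)3·2H2O (2.2 equiv), Cu(OAc)2·H2O (1 equiv), degassed AcOH, rt; chromatographic removal of the minor diastereomer
Reagents that add atoms: none
Why: Snider-type Mn(III)/Cu(II) oxidative free-radical polyene cyclisation: the C4 radical closes ring A and then ring B (both 6-endo) through a chair–chair array of the E,E-diene, which should give the trans ring fusion, the equatorial C9 side chain cis to C20 and the axial C4 ester as in the podocarpate precedent, Cu(II) oxidises the tertiary C8 radical to the exocyclic alkene, and the phenyl ring of the auxiliary shields one face of the C4 radical so that the absolute configuration is set in the first C–C bond formation.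

Step 8
Reactants: 11 the bicyclic keto ester
Product: 13 (1S,2R,5S)-8-phenylmenthyl 12-(benzyloxy)-3α,17-dihydroxy-13,14,15,16-tetranorlabdan-19-oate (C8 epimers; axial 8α-CH2OH expected to predominate), via C17-boryl C3-boryloxy adduct 12 (not isolated)
Conditions: BH3·THF (excess), THF, 0 °C to rt; then 3 M NaOH, 30% H2O2, 0 °C to rt
Reagents that add atoms: hydrogen peroxide OO
Why: Borane reduces the C3 ketone by axial hydride delivery (equatorial 3α-OH) and adds anti-Markovnikov to the 1,1-disubstituted alkene (Brown hydroboration–oxidation) to give the C17 alcohol; the C8 configuration is corrected in step 9 and the hindered ester is not touched.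

Step 9
Reactants: 13 the 3α,17-diol (C8 epimers)
Product: 15 (1S,2R,5S)-8-phenylmenthyl 12-(benzyloxy)-3α-hydroxy-17-oxo-13,14,15,16-tetranorlabdan-19-oate (8α-H, equatorial CHO), via C8-epimeric 17-aldehyde 14 (not isolated)
Conditions: TEMPO (cat.), PhI(OAc)2, CH2Cl2, rt; then DBU (3 equiv), rt
Reagents that add atoms: none
Why: The nitroxyl/PhI(OAc)2 oxidation takes only the primary alcohol, and DBU then equilibrates the C8-epimeric aldehydes through the enol to the isomer with the formyl group equatorial and trans to the C9 side chain (the axial epimer clashes 1,3-diaxially with C20), so the mixture from step 8 should converge on the required C8 configuration.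

Step 10
Reactants: 15 the equatorial 17-aldehyde
Product: 16 12-(benzyloxy)-13,14,15,16-tetranorlabdane-3α,17,19-triol (8α-H)
Conditions: LiAlH4 (excess), THF, 0 °C to reflux; Fieser work-up; auxiliary 8 recovered
Reagents that add atoms: none
Why: LiAlH4 reduces the aldehyde and the hindered neopentyl ester to the C17 and C19 primary alcohols and releases the auxiliary; C8 is no longer epimerisable once reduced.

Step 11
Reactants: 16 the triol
Product: 17 12-(benzyloxy)-3α,17,19-tris(tert-butyldimethylsilyloxy)-13,14,15,16-tetranorlabdane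
Conditions: TBSOTf (4 equiv), 2,6-lutidine, CH2Cl2, 0 °C to rt
Reagents that add atoms: tert-butyldimethylsilyl triflate CC(C)(C)[Si](C)(C)OS(=O)(=O)C(F)(F)F
Why: The silyl triflate silylates all three hydroxyls, including the hindered secondary C3–OH, in one step, and the ethers are orthogonal to hydrogenolysis.

Step 12
Reactants: 17 the tris-TBS benzyl ether
Product: 18 3α,17,19-tris(tert-butyldimethylsilyloxy)-13,14,15,16-tetranorlabdan-12-ol
Conditions: H2 (1 atm), 10% Pd/C, EtOAc, rt
Reagents that add atoms: none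
Why: Hydrogenolysis removes the benzyl ether; no alkene remains and silyl ethers are stable in EtOAc.

Step 13
Reactants: 18 the C12 alcohol
Product: 19 12-iodo-3α,17,19-tris(tert-butyldimethylsilyloxy)-13,14,15,16-tetranorlabdane
Conditions: I2, PPh3, imidazole, CH2Cl2, 0 °C to rt
Reagents that add atoms: iodine II
Why: Garegg–Samuelsson (Appel-type) iodination converts the unhindered primary alcohol into the iodide under neutral conditions.

Step 14
Reactants: 19 the C12 iodide; 20 diethylphosphonoacetic acid
Product: 21 13-(diethoxyphosphoryl)-3α,17,19-tris(tert-butyldimethylsilyloxy)-14,15-dinorlabdan-16-oic acid (C13 epimers)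
Conditions: 20 (2 equiv), LDA (4.2 equiv), THF, −78 °C; then 19, DMPU, −78 °C to rt; cold dilute HCl to pH 3
Reagents that add atoms: none
Why: The dianion of the phosphonoacetic acid is alkylated at carbon by the primary iodide (SN2), forming C12–C13 and delivering the free acid directly; the new C13 stereocentre is uncontrolled and is removed in step 16.

Step 15
Reactants: 22 bromoacetaldehyde diethyl acetal
Product: 23 bromoacetaldehyde (dried CH2Cl2 solution, used at once)
Conditions: 2 M aq. HBr, 80 °C; extraction into CH2Cl2, MgSO4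
Reagents that add atoms: water O
Why: Acid-catalysed acetal hydrolysis frees the unstable α-bromo aldehyde just before use.

Step 16
Reactants: 21 the C13-phosphono C16-acid; 23 bromoacetaldehyde
Product: 25 3,17,19-tris-O-(tert-butyldimethylsilyl)-14-deoxy-17-hydroxyandrographolide, via 2-oxoethyl phosphonoester 24 (not isolated)
Conditions: Cs2CO3 (0.55 equiv), DMF, 0 °C, then 23 (1.5 equiv), 0 °C to rt; then Cs2CO3 (1.5 equiv), rt, same flask
Reagents that add atoms: none
Why: The caesium carboxylate, the only nucleophile present at the first stage, displaces bromide from the α-bromo aldehyde (SN2 at C15, forming O–C15) to give the 2-oxoethyl ester 24. The C13–H of 24, now flanked by ester and phosphonate, is deprotonated by carbonate, the carbanion adds to the aldehyde five atoms away, and the oxaphosphetane collapses with loss of diethyl phosphate to give C13=C14 (intramolecular Horner–Wadsworth–Emmons). The closest known reaction types are the one-flask carboxylate alkylation/intramolecular condensation of α-halo ketones with phosphonoacetic or arylacetic acids to butenolides and the intramolecular HWE of 2-oxoalkyl phosphonoacetates used for cardenolide-type butenolides. The five-membered lactone closes by carbanion attack on the exocyclic aldehyde carbonyl (formally 5-(enolendo)-exo-trig, which the phosphonate-stabilised carbanion negotiates as in those precedents). No stereocentre is created: the C13 stereocentre of 21 is destroyed, so both epimers converge on one product, and the ring allows only the endocyclic alkene. The step needs O-alkylation before olefination and ring closure before intermolecular condensation; this should be secured because the α-carbon of the carboxylate salt is not acidic towards carbonate until the ester has formed and the aldehyde then sits 1,5 to the carbanion, while the silyl ethers are inert.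

Step 17
Reactants: 25 the tris-TBS butenolide
Product: 26 14-deoxy-17-hydroxyandrographolide
Conditions: HF·pyridine, THF/pyridine, 0 °C to rt
Reagents that add atoms: none
Why: Fluoride-mediated desilylation under mildly acidic conditions frees the three hydroxyls and should leave the base-sensitive butenolide and all stereocentres untouched.

**Compound list**
1 | geranyl chloride, (2E)-1-chloro-3,7-dimethylocta-2,6-diene | CC(C)=CCC/C(C)=C/CCl | starting material
2 | [(3E)-4,8-dimethylnona-3,7-dien-1-yl](isopropoxy)dimethylsilane | CC(C)=CCC/C(C)=C/CC[Si](C)(C)OC(C)C | intermediate (not isolated)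
3 | homogeraniol, (3E)-4,8-dimethylnona-3,7-dien-1-ol | CC(C)=CCC/C(C)=C/CCO | intermediate
4 | homogeranyl benzyl ether | CC(C)=CCC/C(C)=C/CCOCc1ccccc1 | intermediate
5 | (2E,6E)-9-(benzyloxy)-2,6-dimethylnona-2,6-dien-1-ol | OC/C(C)=C/CC/C(C)=C/CCOCc1ccccc1 | intermediate
6 | (2E,6E)-9-(benzyloxy)-1-bromo-2,6-dimethylnona-2,6-diene | BrC/C(C)=C/CC/C(C)=C/CCOCc1ccccc1 | intermediate
7 | ethyl 2-methylacetoacetate | CCOC(=O)C(C)C(C)=O | starting material
8 | (+)-8-phenylmenthol, (1S,2R,5S)-5-methyl-2-(2-phenylpropan-2-yl)cyclohexan-1-ol | CC(C)(c1ccccc1)[C@H]1CC[C@H](C)C[C@@H]1O | starting material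
9 | (1S,2R,5S)-8-phenylmenthyl 2-methyl-3-oxobutanoate (C2 epimers) | CC(=O)C(C)C(=O)O[C@H]1C[C@@H](C)CC[C@@H]1C(C)(C)c1ccccc1 | intermediate
10 | (1S,2R,5S)-8-phenylmenthyl (6E,10E)-13-(benzyloxy)-2,6,10-trimethyl-3-oxotrideca-6,10-dienoate (C2 epimers) | O=C(O[C@H]1C[C@@H](C)CC[C@@H]1C(C)(C)c1ccccc1)C(C)C(=O)CC/C(C)=C/CC/C(C)=C/CCOCc1ccccc1 | intermediate
11 | 8-phenylmenthyl 12-(benzyloxy)-3-oxo-13,14,15,16-tetranorlabd-8(17)-en-19-oate (10α-CH3, 5β-H, 9β-H, axial 4α-ester) | C[C@]1(C(=O)O[C@H]3C[C@@H](C)CC[C@@H]3C(C)(C)c3ccccc3)[C@H]2CCC(=C)[C@@H](CCOCc3ccccc3)[C@]2(C)CCC1=O | intermediate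
12 | C17-boryl C3-boryloxy adduct of 11 (drawn as the monomeric RBH2/ROBH2 form, axial C8 epimer) | C[C@]1(C(=O)O[C@H]3C[C@@H](C)CC[C@@H]3C(C)(C)c3ccccc3)[C@H]2CC[C@@H](CB)[C@@H](CCOCc3ccccc3)[C@]2(C)CC[C@H]1OB | intermediate (not isolated)
13 | 8-phenylmenthyl 12-(benzyloxy)-3α,17-dihydroxy-13,14,15,16-tetranorlabdan-19-oate (C8 epimers; SMILES shows the axial 8α-CH2OH epimer) | C[C@]1(C(=O)O[C@H]3C[C@@H](C)CC[C@@H]3C(C)(C)c3ccccc3)[C@H]2CC[C@@H](CO)[C@@H](CCOCc3ccccc3)[C@]2(C)CC[C@H]1O | intermediate
14 | 8-phenylmenthyl 12-(benzyloxy)-3α-hydroxy-17-oxo-13,14,15,16-tetranorlabdan-19-oate, C8 epimers (SMILES shows the axial 8α-CHO epimer) | C[C@]1(C(=O)O[C@H]3C[C@@H](C)CC[C@@H]3C(C)(C)c3ccccc3)[C@H]2CC[C@@H](C=O)[C@@H](CCOCc3ccccc3)[C@]2(C)CC[C@H]1O | intermediate (not isolated)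
15 | 8-phenylmenthyl 12-(benzyloxy)-3α-hydroxy-17-oxo-13,14,15,16-tetranorlabdan-19-oate, 8α-H (equatorial 8β-CHO) | C[C@]1(C(=O)O[C@H]3C[C@@H](C)CC[C@@H]3C(C)(C)c3ccccc3)[C@H]2CC[C@H](C=O)[C@@H](CCOCc3ccccc3)[C@]2(C)CC[C@H]1O | intermediate
16 | 12-(benzyloxy)-13,14,15,16-tetranorlabdane-3α,17,19-triol (8α-H) | C[C@]1(CO)[C@H]2CC[C@H](CO)[C@@H](CCOCc3ccccc3)[C@]2(C)CC[C@H]1O | intermediate
17 | 12-(benzyloxy)-3α,17,19-tris(TBS-oxy)-13,14,15,16-tetranorlabdane | C[C@]1(CO[Si](C)(C)C(C)(C)C)[C@H]2CC[C@H](CO[Si](C)(C)C(C)(C)C)[C@@H](CCOCc3ccccc3)[C@]2(C)CC[C@H]1O[Si](C)(C)C(C)(C)C | intermediate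
18 | 3α,17,19-tris(TBS-oxy)-13,14,15,16-tetranorlabdan-12-ol | C[C@]1(CO[Si](C)(C)C(C)(C)C)[C@H]2CC[C@H](CO[Si](C)(C)C(C)(C)C)[C@@H](CCO)[C@]2(C)CC[C@H]1O[Si](C)(C)C(C)(C)C | intermediate
19 | 12-iodo-3α,17,19-tris(TBS-oxy)-13,14,15,16-tetranorlabdane | C[C@]1(CO[Si](C)(C)C(C)(C)C)[C@H]2CC[C@H](CO[Si](C)(C)C(C)(C)C)[C@@H](CCI)[C@]2(C)CC[C@H]1O[Si](C)(C)C(C)(C)C | intermediate
20 | diethylphosphonoacetic acid, 2-(diethoxyphosphoryl)acetic acid | CCOP(=O)(CC(=O)O)OCC | starting material
21 | 13-(diethoxyphosphoryl)-3α,17,19-tris(TBS-oxy)-14,15-dinorlabdan-16-oic acid (C13 epimers) | C[C@]1(CO[Si](C)(C)C(C)(C)C)[C@H]2CC[C@H](CO[Si](C)(C)C(C)(C)C)[C@@H](CCC(C(=O)O)P(=O)(OCC)OCC)[C@]2(C)CC[C@H]1O[Si](C)(C)C(C)(C)C | intermediate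
22 | bromoacetaldehyde diethyl acetal, 2-bromo-1,1-diethoxyethane | CCOC(CBr)OCC | starting material
23 | bromoacetaldehyde | O=CCBr | intermediate
24 | 2-oxoethyl ester of 21 (C13 epimers) | C[C@]1(CO[Si](C)(C)C(C)(C)C)[C@H]2CC[C@H](CO[Si](C)(C)C(C)(C)C)[C@@H](CCC(C(=O)OCC=O)P(=O)(OCC)OCC)[C@]2(C)CC[C@H]1O[Si](C)(C)C(C)(C)C | intermediate (not isolated)
25 | 3,17,19-tris-O-TBS-14-deoxy-17-hydroxyandrographolide | C[C@]1(CO[Si](C)(C)C(C)(C)C)[C@H]2CC[C@H](CO[Si](C)(C)C(C)(C)C)[C@@H](CCC3=CCOC3=O)[C@]2(C)CC[C@H]1O[Si](C)(C)C(C)(C)C | intermediate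
26 | 14-deoxy-17-hydroxyandrographolide | C[C@]1(CO)[C@H]2CC[C@H](CO)[C@@H](CCC3=CCOC3=O)[C@]2(C)CC[C@H]1O | target

**Step count**
Total steps: 17. Longest linear sequence: 15 (steps 1–4, 6–14, 16, 17).

**Steps most likely to fail, with fallbacks**

Step 7. Facial discrimination by the auxiliary in the first C–C bond formation may be insufficient, and the Cu(II) oxidation may give endocyclic alkene isomers, so that stereochemical purity and material are lost. The fallback replaces auxiliary induction by resolution; it sets out from 6 and 7 and comes back at 16. The dianion of 7 (LDA, 2 equiv) is alkylated with 6 to give ethyl (6E,10E)-13-(benzyloxy)-2,6,10-trimethyl-3-oxotrideca-6,10-dienoate F1. Mn(OAc)3/Cu(OAc)2 in AcOH should give racemic ethyl 12-(benzyloxy)-3-oxo-13,14,15,16-tetranorlabd-8(17)-en-19-oate F2 with the same relative configuration. Its enantiomers are separated by preparative chromatography on a chiral stationary phase. The 10α-methyl enantiomer is taken through the conditions of step 8 to ethyl 12-(benzyloxy)-3α,17-dihydroxy-13,14,15,16-tetranorlabdan-19-oate F3 (C8 epimers) and of step 9 to ethyl 12-(benzyloxy)-3α-hydroxy-17-oxo-13,14,15,16-tetranorlabdan-19-oate F4 (8α-H). LiAlH4 then gives 16.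

Step 16. Bromoacetaldehyde may self-condense or polymerise under carbonate, or may undergo intermolecular condensation before O-alkylation, which would lead to open-chain E-olefin that cannot lactonise. The fallback makes the aldehyde on the ester instead; it sets out from 21 and comes back at 25. The acid 21 is O-allylated (allyl bromide, K2CO3, DMF) to allyl 13-(diethoxyphosphoryl)-3α,17,19-tris(TBS-oxy)-14,15-dinorlabdan-16-oate F5. Ozonolysis (O3, CH2Cl2, −78 °C; PPh3) cuts the terminal alkene to the 2-oxoethyl ester 24. Masamune–Roush conditions (LiCl, DBU, MeCN) close 24 to 25.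

Step 9. Oxidation of the hindered axial CH2OH may stall or spill over to the C3 alcohol, and equilibration at C8 may stay incomplete. The fallback gives up chemoselectivity; it sets out from 13 and comes back at 16. Dess–Martin periodinane oxidises both hydroxyls to 8-phenylmenthyl 12-(benzyloxy)-3,17-dioxo-13,14,15,16-tetranorlabdan-19-oate F6 (C8 epimers). DBU in toluene (non-nucleophilic, to avoid retro-Claisen cleavage) equilibrates it to the 8α-H keto aldehyde F7. LiAlH4 then reduces ketone (axial hydride, 3α-OH), aldehyde and ester to 16.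

Further compounds
F1 | step 7 | ethyl (6E,10E)-13-(benzyloxy)-2,6,10-trimethyl-3-oxotrideca-6,10-dienoate | CCOC(=O)C(C)C(=O)CC/C(C)=C/CC/C(C)=C/CCOCc1ccccc1
F2 | step 7 | ethyl 12-(benzyloxy)-3-oxo-13,14,15,16-tetranorlabd-8(17)-en-19-oate (made as racemate; SMILES shows the enantiomer carried on) | C[C@]1(C(=O)OCC)[C@H]2CCC(=C)[C@@H](CCOCc3ccccc3)[C@]2(C)CCC1=O
F3 | step 7 | ethyl 12-(benzyloxy)-3α,17-dihydroxy-13,14,15,16-tetranorlabdan-19-oate (C8 epimers; axial epimer shown) | C[C@]1(C(=O)OCC)[C@H]2CC[C@@H](CO)[C@@H](CCOCc3ccccc3)[C@]2(C)CC[C@H]1O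
F4 | step 7 | ethyl 12-(benzyloxy)-3α-hydroxy-17-oxo-13,14,15,16-tetranorlabdan-19-oate (8α-H) | C[C@]1(C(=O)OCC)[C@H]2CC[C@H](C=O)[C@@H](CCOCc3ccccc3)[C@]2(C)CC[C@H]1O
F5 | step 16 | allyl 13-(diethoxyphosphoryl)-3α,17,19-tris(TBS-oxy)-14,15-dinorlabdan-16-oate | C[C@]1(CO[Si](C)(C)C(C)(C)C)[C@H]2CC[C@H](CO[Si](C)(C)C(C)(C)C)[C@@H](CCC(C(=O)OCC=C)P(=O)(OCC)OCC)[C@]2(C)CC[C@H]1O[Si](C)(C)C(C)(C)C
F6 | step 9 | 8-phenylmenthyl 12-(benzyloxy)-3,17-dioxo-13,14,15,16-tetranorlabdan-19-oate (C8 epimers; axial epimer shown) | C[C@]1(C(=O)O[C@H]3C[C@@H](C)CC[C@@H]3C(C)(C)c3ccccc3)[C@H]2CC[C@@H](C=O)[C@@H](CCOCc3ccccc3)[C@]2(C)CCC1=O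
F7 | step 9 | 8-phenylmenthyl 12-(benzyloxy)-3,17-dioxo-13,14,15,16-tetranorlabdan-19-oate (8α-H) | C[C@]1(C(=O)O[C@H]3C[C@@H](C)CC[C@@H]3C(C)(C)c3ccccc3)[C@H]2CC[C@H](C=O)[C@@H](CCOCc3ccccc3)[C@]2(C)CCC1=O
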